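The dihydropyran (O1, C2–C6) is cut at O1–C6 and C2–C3. C4 carries three two-carbon arms (C3–CHO, C5–CO2Me and CH2CO2R), so it descends from a desymmetrised methanetriacetate, and the O1–C2–C3–CHO array is a masked acetaldehyde aldol. The key step exploits this: an alkaloid-catalysed ketene–acetaldehyde cyclocondensation forms C2–C3, sets C2 and C3 as a cis-β-lactone and keeps the C3 carbonyl activated; the lactone oxygen later becomes O1 by displacing methoxide at C6. The precursor is the enantiopure acid chloride of the C3 arm, with C4 already bearing an (E)-β-methoxyacrylate (C5, C6) and the bis-silylated hydroxytyrosyl acetate arm.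

Key step: step 10

Remarks
- Pyran locants O1, C2 (methyl), C3 (formyl), C4, C5 (ester), C6 are used for all intermediates. TBS = tert-butyldimethylsilyl. The target is (2S,3R,4R): methyl and formyl trans, formyl and the C4 arm trans.
- Structure check: in the β-lactone of the key step the α-carbon (C3) is bonded directly to C4. Acid chloride plus acetaldehyde minus HCl leaves no methylene between them.
- Assumption: quinidine (step 8) and O-trimethylsilylquinine (step 10) are taken as the pseudoenantiomers that give the (S)-hemiester and the (3R,4S)-lactone. If a trial run shows the opposite sense, the pseudoenantiomeric partner is used under the same conditions.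

Step 1
Reactants: 1 dimethyl (E)-glutaconate; 2 dimethyl malonate
Product: 3 trimethyl 2-(2-methoxy-2-oxoethyl)propane-1,1,3-tricarboxylate
Conditions: 2 (1.5 equiv), NaOMe (0.2 equiv), MeOH, 50 °C; AcOH quench
Reagents that add atoms: none
Why: Michael addition of the malonate anion to C3 of the glutaconate is a classical, thermodynamically driven conjugate addition, and excess malonate should suppress self-addition of the glutaconate.

Step 2
Reactants: 3 trimethyl 2-(2-methoxy-2-oxoethyl)propane-1,1,3-tricarboxylate
Product: 4 trimethyl methanetriacetate (dimethyl 3-(2-methoxy-2-oxoethyl)pentanedioate)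
Conditions: LiCl, H2O (2 equiv), DMSO, 150 °C
Reagents that add atoms: none
Why: Krapcho dealkoxycarbonylation removes one ester only from the geminal diester, because only that carboxylate can lose CO2 to a stabilised ester enolate.

Step 3
Reactants: 4 trimethyl methanetriacetate
Product: 6 dimethyl 3-[(E)-1,3-dimethoxy-3-oxoprop-1-en-2-yl]pentanedioate, via formyl ester 5 (not isolated)
Conditions: LDA (commercial solution, 1.05 equiv), THF, −78 °C; HCO2Me, −78 → 0 °C; then DMF, Me2SO4, 0 °C → rt
Reagents that add atoms: methyl formate COC=O; dimethyl sulfate COS(=O)(=O)OC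
Why: crossed Claisen formylation of the mono-enolate of one of three equivalent arms, then O-methylation of the resulting 1,3-dicarbonyl enolate by a hard electrophile in a dipolar solvent, should give the β-methoxyacrylate; either enol ether geometry serves, because C6 is later substituted by addition–elimination.

Step 4
Reactants: 6 dimethyl 3-[(E)-1,3-dimethoxy-3-oxoprop-1-en-2-yl]pentanedioate
Product: 7 3-[(E)-1,3-dimethoxy-3-oxoprop-1-en-2-yl]pentanedioic acid
Conditions: LiOH·H2O (2.2 equiv), THF/H2O, 0 °C; 1 M HCl to pH 3
Reagents that add atoms: lithium hydroxide [Li+].[OH-]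
Why: saponification should take the two unhindered aliphatic methyl esters and spare the β-methoxyacrylate ester, a vinylogous carbonate whose carbonyl is α-branched and far less electrophilic.

Step 5
Reactants: 7 3-[(E)-1,3-dimethoxy-3-oxoprop-1-en-2-yl]pentanedioic acid
Product: 8 methyl (E)-2-(2,6-dioxooxan-4-yl)-3-methoxyprop-2-enoate (the 3-substituted glutaric anhydride)
Conditions: Ac2O, 60 °C; evaporation with toluene
Reagents that add atoms: none
Why: cyclodehydration of a 3-substituted glutaric acid through the mixed anhydride gives the six-membered anhydride, and the acrylate ester cannot take part.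

Step 6
Reactants: 9 hydroxytyrosol (2-(3,4-dihydroxyphenyl)ethanol)
Product: 10 tris-TBS ether of hydroxytyrosol
Conditions: TBSCl (3.5 equiv), imidazole, DMF, rt
Reagents that add atoms: tert-butyldimethylsilyl chloride CC(C)(C)[Si](C)(C)Cl
Why: exhaustive silylation of all three hydroxyl groups under standard imidazole catalysis avoids any selectivity question at this stage.

Step 7
Reactants: 10 tris-TBS ether of hydroxytyrosol
Product: 11 2-[3,4-bis(TBS-oxy)phenyl]ethanol
Conditions: CSA (0.1 equiv), MeOH/CH2Cl2 1:1, 0 °C
Reagents that add atoms: none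
Why: acid-catalysed methanolysis cleaves the primary alkyl silyl ether much faster than the two aryl silyl ethers, which are stable to acid.

Step 8
Reactants: 8 the glutaric anhydride (1.3 equiv); 11 2-[3,4-bis(TBS-oxy)phenyl]ethanol
Product: 12 (3S)-5-{2-[3,4-bis(TBS-oxy)phenyl]ethoxy}-3-[(E)-1,3-dimethoxy-3-oxoprop-1-en-2-yl]-5-oxopentanoic acid (hemiester)
Conditions: quinidine (1.5 equiv, recovered), toluene, −50 °C; 1 M HCl wash
Reagents that add atoms: none
Why: alkaloid-mediated desymmetrising alcoholysis of a prochiral 3-substituted glutaric anhydride sets C4, because the alkaloid acts as a chiral general base and differentiates the two enantiotopic carbonyl groups; any minor enantiomer should become a separable diastereomer in step 10.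

Step 9
Reactants: 12 the (S)-hemiester
Product: 13 (R)-acid chloride of 12 (same spatial arrangement at C4; the descriptor changes by priority only)
Conditions: (COCl)2 (1.2 equiv), DMF (cat.), CH2Cl2, 0 °C; evaporation, used at once
Reagents that add atoms: oxalyl chloride ClC(=O)C(=O)Cl
Why: chlorination through the catalytic Vilsmeier species is tolerated by aryl silyl ethers and by the push–pull enol ether, and working cold without storage should prevent acyl exchange between the two arms, which would erode C4.

Step 10
Reactants: 13 the (R)-acid chloride; 14 acetaldehyde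
Product: 16 cis-β-lactone, 2-[3,4-bis(TBS-oxy)phenyl]ethyl (3R,4E)-5-methoxy-4-(methoxycarbonyl)-3-[(3R,4S)-4-methyl-2-oxooxetan-3-yl]pent-4-enoate, via ketene 15 (not isolated)
Conditions: O-trimethylsilylquinine (15 mol%), LiClO4 (1 equiv), iPr2NEt (2.5 equiv), MeCHO (5 equiv), CH2Cl2/Et2O, −78 °C, slow addition of 13
Reagents that add atoms: none
Why: iPr2NEt dehydrochlorinates 13 to ketene 15, the quinuclidine nitrogen of the alkaloid adds to give an acylammonium (Z)-enolate, and this attacks lithium-activated acetaldehyde through a closed chair-like transition state to form C2–C3. The closest known reaction type is the cinchona alkaloid/LiClO4-catalysed acyl halide–aldehyde cyclocondensation of alkyl-substituted ketenes with enolisable aliphatic aldehydes. The aldolate oxygen then closes the four-membered ring by 4-exo-trig attack on the acylammonium carbonyl and releases the catalyst. C3 is set by the enolate face left open by the alkaloid and C2 by the lithium-bridged transition state, which places methyl and the C4 residue cis on the lactone, so reagent control should give the (3R,4S)-lactone over the intrinsic bias of C4. The step needs ketene formation at one site only, secured because the acid chloride is the only carbonyl that the amine can dehydrohalogenate (the esters and the β-methoxyacrylate are inert), and it needs cross-reaction over ketene dimerisation, secured by adding 13 slowly to excess acetaldehyde. The cis-lactone corresponds to the 2,3-trans relationship of methyl and formyl in the pyran.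

Step 11
Reactants: 16 the cis-β-lactone
Product: 17 β-hydroxy Weinreb amide (2S,3R,4R in pyran locants): 2-[3,4-bis(TBS-oxy)phenyl]ethyl ester carrying C3–C(=O)N(OMe)Me and a free C2 hydroxyl
Conditions: MeNHOMe·HCl (3 equiv), Me2AlCl (3 equiv), CH2Cl2, −30 → 0 °C; aq. potassium sodium tartrate
Reagents that add atoms: N,O-dimethylhydroxylamine hydrochloride CNOC.Cl
Why: the aluminium amide attacks the strained lactone acyl carbon far faster than the unstrained esters and cleaves the acyl–oxygen bond, so C2 and C3 are not touched (Weinreb amidation).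

Step 12
Reactants: 17 the β-hydroxy Weinreb amide
Product: 18 methyl (2S,3R,4R)-4-(2-{2-[3,4-bis(TBS-oxy)phenyl]ethoxy}-2-oxoethyl)-3-[methoxy(methyl)carbamoyl]-2-methyl-3,4-dihydro-2H-pyran-5-carboxylate
Conditions: PPTS (0.2 equiv), toluene, 5 Å MS, 70 °C
Reagents that add atoms: none
Why: acid-catalysed addition–elimination of the C2 hydroxyl at C6 (vinylogous transesterification) closes the ring in 6-endo-trig mode with loss of methanol, which the sieves take up, and no stereocentre is involved.

Step 13
Reactants: 18 the pyran Weinreb amide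
Product: 19 bis-TBS ether of the target (C3 formyl)
Conditions: Cp2Zr(H)Cl (1.6 equiv), THF, rt, 20 min; SiO2 filtration
Reagents that add atoms: none
Why: Schwartz-reagent reduction adds Zr–H to the amide carbonyl to give a stable zirconated hemiaminal that releases the aldehyde only on work-up, while esters and the push–pull alkene react much more slowly and the neutral conditions should leave C3 unchanged.

Step 14
Reactants: 19 bis-TBS ether of the target
Product: 20 target, methyl (2S,3R,4R)-4-{2-[2-(3,4-dihydroxyphenyl)ethoxy]-2-oxoethyl}-3-formyl-2-methyl-3,4-dihydro-2H-pyran-5-carboxylate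
Conditions: HF·pyridine, pyridine, THF, 0 °C
Reagents that add atoms: none
Why: fluoride cleaves both aryl silyl ethers under buffered, weakly acidic conditions that should neither epimerise C3 nor open the ring by β-elimination.

Compound list
1 | dimethyl (E)-glutaconate | COC(=O)/C=C/CC(=O)OC | starting material
2 | dimethyl malonate | COC(=O)CC(=O)OC | starting material
3 | trimethyl 2-(2-methoxy-2-oxoethyl)propane-1,1,3-tricarboxylate | COC(=O)CC(CC(=O)OC)C(C(=O)OC)C(=O)OC | intermediate
4 | trimethyl methanetriacetate | COC(=O)CC(CC(=O)OC)CC(=O)OC | intermediate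
5 | dimethyl 3-(1-methoxy-1,3-dioxopropan-2-yl)pentanedioate (formyl ester, present as its lithium enolate) | COC(=O)CC(CC(=O)OC)C(C=O)C(=O)OC | intermediate
6 | dimethyl 3-[(E)-1,3-dimethoxy-3-oxoprop-1-en-2-yl]pentanedioate | COC(=O)CC(CC(=O)OC)/C(C(=O)OC)=C\OC | intermediate
7 | 3-[(E)-1,3-dimethoxy-3-oxoprop-1-en-2-yl]pentanedioic acid | OC(=O)CC(CC(=O)O)/C(C(=O)OC)=C\OC | intermediate
8 | methyl (E)-2-(2,6-dioxooxan-4-yl)-3-methoxyprop-2-enoate | O=C1CC(CC(=O)O1)/C(C(=O)OC)=C\OC | intermediate
9 | hydroxytyrosol | OCCc1ccc(O)c(O)c1 | starting material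
10 | tris-TBS ether of hydroxytyrosol | CC(C)(C)[Si](C)(C)OCCc1ccc(O[Si](C)(C)C(C)(C)C)c(O[Si](C)(C)C(C)(C)C)c1 | intermediate
11 | 2-[3,4-bis(TBS-oxy)phenyl]ethanol | OCCc1ccc(O[Si](C)(C)C(C)(C)C)c(O[Si](C)(C)C(C)(C)C)c1 | intermediate
12 | (S)-hemiester | OC(=O)C[C@@H](CC(=O)OCCc1ccc(O[Si](C)(C)C(C)(C)C)c(O[Si](C)(C)C(C)(C)C)c1)/C(C(=O)OC)=C\OC | intermediate
13 | (R)-acid chloride | ClC(=O)C[C@@H](CC(=O)OCCc1ccc(O[Si](C)(C)C(C)(C)C)c(O[Si](C)(C)C(C)(C)C)c1)/C(C(=O)OC)=C\OC | intermediate
14 | acetaldehyde | CC=O | starting material
15 | (R)-ketene from 13 | O=C=C[C@@H](CC(=O)OCCc1ccc(O[Si](C)(C)C(C)(C)C)c(O[Si](C)(C)C(C)(C)C)c1)/C(C(=O)OC)=C\OC | intermediate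
16 | cis-β-lactone, (3R,4S) in the oxetanone, (R) at C4 of the chain | O=C1O[C@@H](C)[C@H]1[C@@H](CC(=O)OCCc2ccc(O[Si](C)(C)C(C)(C)C)c(O[Si](C)(C)C(C)(C)C)c2)/C(C(=O)OC)=C\OC | intermediate
17 | β-hydroxy Weinreb amide | CON(C)C(=O)[C@@H]([C@H](C)O)[C@@H](CC(=O)OCCc1ccc(O[Si](C)(C)C(C)(C)C)c(O[Si](C)(C)C(C)(C)C)c1)/C(C(=O)OC)=C\OC | intermediate
18 | pyran Weinreb amide (2S,3R,4R) | COC(=O)C1=CO[C@@H](C)[C@H](C(=O)N(C)OC)[C@H]1CC(=O)OCCc1ccc(O[Si](C)(C)C(C)(C)C)c(O[Si](C)(C)C(C)(C)C)c1 | intermediate
19 | bis-TBS ether of the target | COC(=O)C1=CO[C@@H](C)[C@H](C=O)[C@H]1CC(=O)OCCc1ccc(O[Si](C)(C)C(C)(C)C)c(O[Si](C)(C)C(C)(C)C)c1 | intermediate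
20 | CNP0172886.1 | COC(=O)C1=CO[C@@H](C)[C@H](C=O)[C@H]1CC(=O)OCCc1ccc(O)c(O)c1 | target

Total step count: 14 (12 on the main line, 2 for the alcohol 11).
Longest linear sequence: 12 steps (from 1 or 2 through steps 1–5 and 8–14 to 20).

Steps most likely to fail

1. Step 10. The enolate face imposed by the alkaloid may be mismatched with the bias of the neighbouring C4 centre, so that facial selectivity falls, or the hindered ketene may dimerise faster than it is trapped. The fallback is an auxiliary-controlled Evans syn-aldol, which sets out from 12 and returns at 17. The acid 12 is activated as its pivalic mixed anhydride (PivCl, Et3N, THF, −20 °C) and acylates (R)-4-benzyloxazolidin-2-one in the presence of LiCl to give the N-acyl oxazolidinone F1. Enolisation with Bu2BOTf/iPr2NEt (CH2Cl2, −78 °C) and addition of acetaldehyde should give the syn-aldol adduct F2 with the C2 and C3 configurations dictated by the auxiliary. Transamidation with MeNHOMe·HCl/AlMe3 then releases the auxiliary and gives 17.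

2. Step 8. Acyl transfer to the bulky alcohol may be sluggish at low temperature, or the two enantiotopic carbonyl groups may be poorly differentiated. The fallback sets out from 8 and returns at 12, using a small alcohol, for which such openings are best documented, and then exchanging the arms. Quinine-mediated opening with allyl alcohol (toluene, −50 °C) attacks the other enantiotopic carbonyl and gives the allyl hemiester F3. Esterification of its free acid with 11 (EDC·HCl, DMAP, CH2Cl2) gives the mixed allyl/hydroxytyrosyl diester F4. Deallylation with Pd(PPh3)4 (zerovalent palladium) and morpholine in THF frees the other arm and gives 12.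

3. Step 12. Methanol exchange at C6 may stall, or the acid may dehydrate the β-hydroxy amide across C2–C3. The fallback sets out from 17 and returns at 18 through the hemiacetal. Aqueous acid (1 M HCl, THF, rt) hydrolyses the enol ether to the formyl ester, which the C2 hydroxyl should trap as the cyclic lactol F5 (mixture at C5 and C6). Acid-catalysed dehydration (CSA, toluene, 4 Å MS, 50 °C), driven by conjugation with the C5 ester, gives 18.

Further compounds
F1 | step 10 | (4R)-4-benzyl-3-acyl-oxazolidin-2-one derived from acid 12 | O=C1OC[C@@H](Cc2ccccc2)N1C(=O)C[C@@H](CC(=O)OCCc1ccc(O[Si](C)(C)C(C)(C)C)c(O[Si](C)(C)C(C)(C)C)c1)/C(C(=O)OC)=C\OC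
F2 | step 10 | Evans syn-aldol adduct of F1 with acetaldehyde (2S,3R,4R in pyran locants) | O=C1OC[C@@H](Cc2ccccc2)N1C(=O)[C@@H]([C@H](C)O)[C@@H](CC(=O)OCCc1ccc(O[Si](C)(C)C(C)(C)C)c(O[Si](C)(C)C(C)(C)C)c1)/C(C(=O)OC)=C\OC
F3 | step 8 | (3R)-5-(allyloxy)-3-[(E)-1,3-dimethoxy-3-oxoprop-1-en-2-yl]-5-oxopentanoic acid | C=CCOC(=O)C[C@@H](CC(=O)O)/C(C(=O)OC)=C\OC
F4 | step 8 | (R)-mixed diester, allyl on the C3 arm and 2-[3,4-bis(TBS-oxy)phenyl]ethyl on the acetate arm | C=CCOC(=O)C[C@@H](CC(=O)OCCc1ccc(O[Si](C)(C)C(C)(C)C)c(O[Si](C)(C)C(C)(C)C)c1)/C(C(=O)OC)=C\OC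
F5 | step 12 | cyclic lactol (6-hydroxytetrahydropyran) of the hydrolysed enol ether, Weinreb amide at C3 | COC(=O)C1C(O)O[C@@H](C)[C@H](C(=O)N(C)OC)[C@H]1CC(=O)OCCc1ccc(O[Si](C)(C)C(C)(C)C)c(O[Si](C)(C)C(C)(C)C)c1
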